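**Retrosynthetic overview**
- The target comes from one oxidation of an 8α-acetoxy decalin that carries a 4α-CH2OH and a but-3-enyl chain at C9. CH2OH becomes the C18 acid and CH=CH2 becomes the C13 acid.
- That alcohol comes from its 3β-hydroxy analogue by radical removal of the C3 oxygen through a cyclic 3,18-thionocarbonate.
- Key step: an acyclic epoxy-triene closes ring A (C4–C5) and then ring B (C9–C10) in one cascade. External acetate ends the cascade at C8, so the C8–OAc bond and all five stereocentres are set together.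
- The (2S,3S)-epoxide comes from asymmetric epoxidation of an E-allylic alcohol, made by allylic oxidation of an all-E tetraene.
- The tetraene comes from farnesyl bromide and allylmagnesium chloride.

Assumption: positions follow labdane numbering (C4 bears CH3/CO2H, C8 bears CH3/OAc, C9 bears the side chain, C10 bears the angular CH3), and trans,trans-farnesyl bromide is bought as such.

**Step 1**
Reactants: 1 (2E,6E)-farnesyl bromide; 2 allylmagnesium chloride
Product: 3 (5E,9E)-6,10,14-trimethylpentadeca-1,5,9,13-tetraene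
Conditions: 2 (1.5 equiv), THF–Et2O, 0 °C to rt
Reagents that add atoms: none
Why: Uncatalysed allyl Grignard/allylic bromide coupling (SN2 at the primary carbon) forms no farnesyl cation or metal-allyl, so both E-alkenes are kept and no stereocentre is made.

**Step 2**
Reactants: 3 (5E,9E)-6,10,14-trimethylpentadeca-1,5,9,13-tetraene
Product: 4 (2E,6E,10E)-2,6,10-trimethylpentadeca-2,6,10,14-tetraen-1-ol
Conditions: SeO2 (0.1 equiv), salicylic acid (0.1 equiv), t-BuOOH (3 equiv), CH2Cl2, 0 °C to rt; stopped near half conversion, 3 recycled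
Reagents that add atoms: tert-butyl hydroperoxide, CC(C)(C)OO (oxygen relayed through selenium dioxide, O=[Se]=O)
Why: The Riley allylic oxidation (ene reaction, then [2,3]-shift) prefers the exposed terminal isopropylidene and oxidises only its E-methyl, and this E-CH2OH geometry later decides which C4 substituent is equatorial.

**Step 3**
Reactants: 4 (2E,6E,10E)-2,6,10-trimethylpentadeca-2,6,10,14-tetraen-1-ol
Product: 5 [(2S,3S)-3-[(3E,7E)-3,7-dimethyldodeca-3,7,11-trienyl]-2-methyloxiran-2-yl]methanol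
Conditions: Ti(OiPr)4 (10 mol %), L-(+)-diethyl tartrate (12 mol %), t-BuOOH (2 equiv, decane), 4 Å MS, CH2Cl2, −20 °C
Reagents that add atoms: tert-butyl hydroperoxide, CC(C)(C)OO
Why: In the Katsuki–Sharpless asymmetric epoxidation the allylic OH binds titanium, so only the C3=C4 alkene reacts, and L-(+)-tartrate gives the (2S,3S)-trans-epoxide (typically above 90 % ee), which is the source of absolute configuration.

**Step 4 (key step)**
Reactants: 5 [(2S,3S)-3-[(3E,7E)-3,7-dimethyldodeca-3,7,11-trienyl]-2-methyloxiran-2-yl]methanol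
Product: 8 8α-acetoxy-15,16-dinorlabd-13-ene-3β,18-diol (3S,4R,5R,8R,9R,10S), via silyl ether 6 (not isolated), via bis-silyl ether 7 (not isolated)
Conditions: Me3SiOAc (6 equiv), Me3SiOSO2CF3 (0.25 equiv), CH2Cl2 (0.01 M), −78 °C, 1 h; Et3N quench; then 1 M aq. citric acid, THF, rt
Reagents that add atoms: trimethylsilyl acetate, CC(=O)O[Si](C)(C)C
Why: Proposed new method: Me3Si+ first caps the free OH (6) and then silylates the oxirane oxygen; the C5=C10 alkene opens the epoxide at tertiary C4 from the back (inversion) in a chair–chair fold, C9=C8 adds to the C10 cation, and the carbonyl oxygen of Me3SiOAc takes the C8 cation from the equatorial α face (the β face is blocked by the axial C10 methyl), releasing Me3Si+ to carry a silyl-transfer chain; every addition is anti across an E-alkene (Stork–Eschenmoser rule), so the E-CH2OSi group ends equatorial (C18) and the C4 methyl axial, H5 and H9 end α, the C10 and C8 methyls end β, and the (3S)-epoxide carbon fixes the normal absolute series; the closest known chemistry is the Lewis-acid epoxide-initiated cation–olefin polycyclisation, combined with capture of the last cation by an external oxygen nucleophile as in solvolytic formate or trifluoroacetate polyene cyclisations and with silyl-triflate-catalysed transfer from silylated nucleophiles.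

**Step 5**
Reactants: 8 8α-acetoxy-15,16-dinorlabd-13-ene-3β,18-diol
Product: 11 8α-acetoxy-15,16-dinorlabd-13-en-18-ol (4R,5R,8R,9R,10S), via thionocarbonate 9 (not isolated), via stannyl thiocarbonate 10 (not isolated)
Conditions: 1,1'-thiocarbonyldiimidazole (1.2 equiv), 4-(dimethylamino)pyridine (0.1 equiv), PhMe, 90 °C; then Bu3SnH (2 equiv), azobisisobutyronitrile (0.2 equiv), 110 °C; then K2CO3 (0.2 equiv), MeOH–H2O, rt
Reagents that add atoms: 1,1'-thiocarbonyldiimidazole, S=C(n1ccnc1)n1ccnc1 (C=S carried in 9 and 10 only); tributyltin hydride, CCCC[SnH](CCCC)CCCC (Bu3Sn carried in 10 only)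
Why: In this cyclic-thionocarbonate variant of the Barton–McCombie deoxygenation the tin radical adds to C=S, the adduct breaks the secondary C3–O bond rather than the neopentyl primary C18–O bond, hydrogen transfer gives the C3 methylene, mild hydrolysis frees the 18-OH, and no remaining stereocentre is touched.

**Step 6**
Reactants: 11 8α-acetoxy-15,16-dinorlabd-13-en-18-ol
Product: 12 8α-acetoxy-14,15,16-trinorlabdane-13,18-dioic acid = (1R,4aS,5R,6R,8aR)-6-acetoxy-5-(2-carboxyethyl)-1,4a,6-trimethyldecahydronaphthalene-1-carboxylic acid (target)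
Conditions: RuCl3·xH2O (5 mol %), NaIO4 (8 equiv), EtOAc–MeCN–H2O, 0 °C to rt
Reagents that add atoms: sodium periodate, [Na+].[O-]I(=O)(=O)=O; water, O
Why: Ruthenium tetroxide made in situ (Sharpless RuCl3/NaIO4 oxidation) cleaves the monosubstituted alkene to the C13 acid and takes the neopentyl CH2OH through its aldehyde hydrate to the C18 acid in the same pot, while the hindered tertiary acetate survives and none of the five stereocentres can epimerise.

**Compound list**
1 | (2E,6E)-farnesyl bromide | CC(C)=CCC/C(C)=C/CC/C(C)=C/CBr | starting material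
2 | allylmagnesium chloride | C=CC[Mg]Cl | starting material
3 | (5E,9E)-6,10,14-trimethylpentadeca-1,5,9,13-tetraene | CC(C)=CCC/C(C)=C/CC/C(C)=C/CCC=C | intermediate
4 | (2E,6E,10E)-2,6,10-trimethylpentadeca-2,6,10,14-tetraen-1-ol | OC/C(C)=C/CC/C(C)=C/CC/C(C)=C/CCC=C | intermediate
5 | [(2S,3S)-3-[(3E,7E)-3,7-dimethyldodeca-3,7,11-trienyl]-2-methyloxiran-2-yl]methanol | OC[C@]1(C)O[C@H]1CC/C(C)=C/CC/C(C)=C/CCC=C | intermediate
6 | O-trimethylsilyl ether of 5 | C[Si](C)(C)OC[C@]1(C)O[C@H]1CC/C(C)=C/CC/C(C)=C/CCC=C | intermediate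
7 | 8α-acetoxy-3β,18-bis(trimethylsilyloxy)-15,16-dinorlabd-13-ene | CC(=O)O[C@]1(C)CC[C@@H]2[C@](C)(CC[C@H](O[Si](C)(C)C)[C@@]2(C)CO[Si](C)(C)C)[C@H]1CCC=C | intermediate
8 | 8α-acetoxy-15,16-dinorlabd-13-ene-3β,18-diol | CC(=O)O[C@]1(C)CC[C@@H]2[C@](C)(CC[C@H](O)[C@@]2(C)CO)[C@H]1CCC=C | intermediate
9 | cyclic 3β,18-thionocarbonate of 8 | CC(=O)O[C@]1(C)CC[C@@H]2[C@](C)(CC[C@H](O3)[C@@]2(C)COC3=S)[C@H]1CCC=C | intermediate
10 | 18-O-[(tributylstannylsulfanyl)carbonyl] derivative of 11 | CC(=O)O[C@]1(C)CC[C@@H]2[C@](C)(CCC[C@@]2(C)COC(=O)S[Sn](CCCC)(CCCC)CCCC)[C@H]1CCC=C | intermediate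
11 | 8α-acetoxy-15,16-dinorlabd-13-en-18-ol | CC(=O)O[C@]1(C)CC[C@@H]2[C@](C)(CCC[C@@]2(C)CO)[C@H]1CCC=C | intermediate
12 | 8α-acetoxy-14,15,16-trinorlabdane-13,18-dioic acid | CC(=O)O[C@]1(C)CC[C@@H]2[C@](C)(CCC[C@@]2(C)C(=O)O)[C@H]1CCC(=O)O | target

**Total step count:** 6. **Longest linear sequence:** 6.

**Steps most likely to fail**

Step 4. Proton loss at C8, a hydride shift to the 3-ketone, or attack of the side-chain vinyl group on the C8 cation may outrun acetate capture. The fallback separates ring formation from acetate installation and runs from 5 back to 9.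
- Compound 5 is cyclised in wet hexafluoroisopropanol with Ph4PBF4, so that water ends the cascade and gives 15,16-dinorlabd-13-ene-3β,8α,18-triol F1.
- Thiocarbonyldiimidazole engages only the 1,3-diol and gives 8α-hydroxy-15,16-dinorlabd-13-ene-3β,18-diyl thionocarbonate F2.
- Acetyl chloride with N,N-dimethylaniline acylates the tertiary alcohol and gives 9, isolated this time, which enters the tin hydride stage of step 5.

Step 2. Selectivity among three trisubstituted alkenes is only moderate and over-oxidation costs material. The fallback builds the E-allylic alcohol by cleavage and olefination, and runs from 3 back to 4.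
- N-bromosuccinimide in aqueous THF attacks the terminal isopropylidene and gives (6E,10E)-3-bromo-2,6,10-trimethylpentadeca-6,10,14-trien-2-ol F3.
- K2CO3 in methanol closes it to 2,2-dimethyl-3-[(3E,7E)-3,7-dimethyldodeca-3,7,11-trienyl]oxirane F4.
- H5IO6 in aqueous THF cleaves this to (4E,8E)-4,8-dimethyltrideca-4,8,12-trienal F5.
- Wittig olefination with Ph3P=C(CH3)CO2Et gives ethyl (2E,6E,10E)-2,6,10-trimethylpentadeca-2,6,10,14-tetraenoate F6.
- iBu2AlH reduces F6 to 4.

Step 5. Tin radicals may add to the terminal alkene, some C18–O scission may occur, and the telescoped format is demanding. The fallback removes the C3 oxygen by an ionic route and runs from 8 back to 11.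
- tert-Butyldimethylsilyl chloride with imidazole protects only the primary alcohol and gives 8α-acetoxy-18-(tert-butyldimethylsilyloxy)-15,16-dinorlabd-13-en-3β-ol F7.
- Dess–Martin periodinane gives 8α-acetoxy-18-(tert-butyldimethylsilyloxy)-15,16-dinorlabd-13-en-3-one F8.
- p-Toluenesulfonyl hydrazide gives the 3-tosylhydrazone F9.
- Catecholborane followed by NaOAc·3H2O gives 8α-acetoxy-18-(tert-butyldimethylsilyloxy)-15,16-dinorlabd-13-ene F10.
- HF·pyridine frees 11.

**Further compounds**
F1 | step 4 | 15,16-dinorlabd-13-ene-3β,8α,18-triol | O[C@]1(C)CC[C@@H]2[C@](C)(CC[C@H](O)[C@@]2(C)CO)[C@H]1CCC=C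
F2 | step 4 | 8α-hydroxy-15,16-dinorlabd-13-ene-3β,18-diyl thionocarbonate | O[C@]1(C)CC[C@@H]2[C@](C)(CC[C@H](O3)[C@@]2(C)COC3=S)[C@H]1CCC=C
F3 | step 2 | (6E,10E)-3-bromo-2,6,10-trimethylpentadeca-6,10,14-trien-2-ol (racemic) | CC(C)(O)C(Br)CC/C(C)=C/CC/C(C)=C/CCC=C
F4 | step 2 | 2,2-dimethyl-3-[(3E,7E)-3,7-dimethyldodeca-3,7,11-trienyl]oxirane (racemic) | CC1(C)OC1CC/C(C)=C/CC/C(C)=C/CCC=C
F5 | step 2 | (4E,8E)-4,8-dimethyltrideca-4,8,12-trienal | O=CCC/C(C)=C/CC/C(C)=C/CCC=C
F6 | step 2 | ethyl (2E,6E,10E)-2,6,10-trimethylpentadeca-2,6,10,14-tetraenoate | CCOC(=O)/C(C)=C/CC/C(C)=C/CC/C(C)=C/CCC=C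
F7 | step 5 | 8α-acetoxy-18-(tert-butyldimethylsilyloxy)-15,16-dinorlabd-13-en-3β-ol | CC(=O)O[C@]1(C)CC[C@@H]2[C@](C)(CC[C@H](O)[C@@]2(C)CO[Si](C)(C)C(C)(C)C)[C@H]1CCC=C
F8 | step 5 | 8α-acetoxy-18-(tert-butyldimethylsilyloxy)-15,16-dinorlabd-13-en-3-one | CC(=O)O[C@]1(C)CC[C@@H]2[C@](C)(CCC(=O)[C@@]2(C)CO[Si](C)(C)C(C)(C)C)[C@H]1CCC=C
F9 | step 5 | 3-tosylhydrazone of F8 | CC(=O)O[C@]1(C)CC[C@@H]2[C@](C)(CCC(=NNS(=O)(=O)c3ccc(C)cc3)[C@@]2(C)CO[Si](C)(C)C(C)(C)C)[C@H]1CCC=C
F10 | step 5 | 8α-acetoxy-18-(tert-butyldimethylsilyloxy)-15,16-dinorlabd-13-ene | CC(=O)O[C@]1(C)CC[C@@H]2[C@](C)(CCC[C@@]2(C)CO[Si](C)(C)C(C)(C)C)[C@H]1CCC=C
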